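**Plan**

- Retrosynthesis: after the two O–Si bonds, the C1–C2 and C5–C6 bonds of ring A are cut (retro-[4+2] with formal return of methanol), then the phenol ester C–O bond of the resulting ynoate, then the two O-alkyl bonds on ring B.
- Enabling feature: in ring A the carbonyl-bearing C1 and the propyl-bearing C6 are adjacent and correspond to C2 and C3 of a hex-2-ynoate. C2–C5, with oxygen on C2 and C4, correspond to the four-carbon chain of acetoacetate.
- Forward order: ring B is bought intact as methyl divarinate and adjusted (4-O-benzyl, 2-O-methyl, debenzylation). The hex-2-ynoyl chain is joined through the phenol oxygen. Ring A is built last by cycloaddition and aromatisation, and the silyl groups are then removed.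
- Stereochemistry: the target has no stereocentre. The single transient stereocentre of the cycloadduct disappears on aromatisation.

Key step: step 7

Remark: methyl divarinate is taken as a purchasable compound. The double-bond geometry of 8, 9 and 10 is immaterial because these carbons end up in the aromatic ring, so their SMILES carry no E/Z descriptor.

**Route**

Step 1
Reactants: 1 methyl divarinate (methyl 2,4-dihydroxy-6-propylbenzoate)
Product: 2 methyl 4-(benzyloxy)-2-hydroxy-6-propylbenzoate
Conditions: BnBr (1.05 equiv), K2CO3 (1.1 equiv), acetone, reflux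
Reagents that add atoms: benzyl bromide, BrCc1ccccc1
Why: Williamson etherification; the 2-hydroxyl is tied up in a hydrogen bond to the ester carbonyl and is the poorer nucleophile, so the free 4-hydroxyl should be alkylated selectively.

Step 2
Reactants: 2 methyl 4-(benzyloxy)-2-hydroxy-6-propylbenzoate
Product: 3 methyl 4-(benzyloxy)-2-methoxy-6-propylbenzoate
Conditions: MeI (3 equiv), K2CO3 (2 equiv), DMF, 50 °C
Reagents that add atoms: iodomethane, CI
Why: Williamson methylation of the remaining chelated phenol, which a polar aprotic solvent and excess electrophile should drive to completion; no other nucleophilic site is present.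

Step 3
Reactants: 3 methyl 4-(benzyloxy)-2-methoxy-6-propylbenzoate
Product: 4 methyl 4-hydroxy-2-methoxy-6-propylbenzoate
Conditions: H2 (1 atm), Pd/C (10 wt% Pd), EtOAc, rt
Reagents that add atoms: none
Why: catalytic hydrogenolysis of the benzyl aryl ether; the methyl ether, methyl ester and arene are inert under these conditions.

Step 4
Reactants: 4 methyl 4-hydroxy-2-methoxy-6-propylbenzoate; 5 hex-2-ynoic acid
Product: 6 4-(methoxycarbonyl)-3-methoxy-5-propylphenyl hex-2-ynoate
Conditions: DCC (1.1 equiv), DMAP (0.05 equiv), CH2Cl2, 0 °C → rt
Reagents that add atoms: none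
Why: Steglich esterification of an unhindered linear acid with a phenol; low temperature and a small DMAP charge should keep conjugate addition of the catalyst to the β-alkyl ynoate in check.

Step 5
Reactants: 7 methyl acetoacetate
Product: 8 methyl 3-(trimethylsilyloxy)but-2-enoate (E/Z mixture)
Conditions: TMSCl (1.2 equiv), Et3N (1.3 equiv), hexane, rt; filtration, distillation
Reagents that add atoms: chlorotrimethylsilane, C[Si](C)(C)Cl
Why: O-silylation of the enol of a β-keto ester under amine-base soft enolisation, the standard entry to β-silyloxy enoates.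

Step 6
Reactants: 8 methyl 3-(trimethylsilyloxy)but-2-enoate
Product: 10 1-methoxy-1,3-bis(trimethylsilyloxy)buta-1,3-diene, via lithium dienolate 9 (not isolated)
Conditions: LiN(iPr)2 (1.1 equiv), THF, −78 °C; then TMSCl (1.2 equiv), −78 → 0 °C; evaporation, pentane, filtration under argon, used at once
Reagents that add atoms: chlorotrimethylsilane, C[Si](C)(C)Cl
Why: kinetic γ-deprotonation of the vinylogous ester gives the cross-conjugated ester dienolate, and the hard silyl chloride traps it on oxygen to give the ketene silyl acetal; this is the usual preparation of 1-alkoxy-1,3-bis(silyloxy)dienes.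

Step 7
Reactants: 6 4-(methoxycarbonyl)-3-methoxy-5-propylphenyl hex-2-ynoate; 10 1-methoxy-1,3-bis(trimethylsilyloxy)buta-1,3-diene
Product: 12 4-(methoxycarbonyl)-3-methoxy-5-propylphenyl 6-propyl-2,4-bis(trimethylsilyloxy)benzoate, via cyclohexa-1,4-diene cycloadduct 11 (not isolated)
Conditions: 10 (3 equiv), toluene, sealed tube under argon, 120 °C, 24–48 h; volatiles removed in vacuo
Reagents that add atoms: none
Why: Diels–Alder cycloaddition followed by aromatising elimination, the known route from 1-alkoxy-1,3-bis(silyloxy)butadienes and alk-2-ynoates to 6-alkylresorcylates, applied here to an aryl ynoate in place of an alkyl one. The CH2 terminus of the diene, its most nucleophilic carbon, should bond to the propyl-bearing β-carbon of the ynoate and the ketene-acetal carbon to the α-carbon, so that the C5–C6 and C1–C2 bonds of ring A form in a strongly asynchronous intermolecular [4+2] closure of the six-membered carbocycle. Cycloadduct 11 should then lose methanol by 1,4-elimination (methoxide from the ketal carbon C2, hydrogen from the C5 methylene), which leaves silyloxy groups at C2 and C4 and makes the ring aromatic. The only stereocentre formed, the mixed ketal carbon of 11, arises as a racemate and is erased by this elimination, so no stereocontrol is required. The step needs regioselectivity (propyl next to the former CH2 terminus) and chemoselectivity (cycloaddition, not acyl transfer from the aryl ester or attack on the methyl ester). The first rests on the matched polarisation of the 1,3-dioxygenated diene and the ynoate; the second on purely thermal conditions without Lewis acid or fluoride, helped by the aryl ester lowering the alkyne LUMO below that of an alkyl ynoate.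

Step 8
Reactants: 12 4-(methoxycarbonyl)-3-methoxy-5-propylphenyl 6-propyl-2,4-bis(trimethylsilyloxy)benzoate
Product: 13 4-(methoxycarbonyl)-3-methoxy-5-propylphenyl 2,4-dihydroxy-6-propylbenzoate (CNP0177078.0)
Conditions: 1 M aq. HCl, THF, 0 °C → rt
Reagents that add atoms: none
Why: acid hydrolysis of aryl trimethylsilyl ethers, which are far more labile than the depside and methyl esters; any mono-silylated material or residual 11 in the crude should converge on 13 under the same conditions.

**Compound list**

1 | methyl divarinate (methyl 2,4-dihydroxy-6-propylbenzoate) | CCCc1cc(O)cc(O)c1C(=O)OC | starting material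
2 | methyl 4-(benzyloxy)-2-hydroxy-6-propylbenzoate | CCCc1cc(OCc2ccccc2)cc(O)c1C(=O)OC | intermediate
3 | methyl 4-(benzyloxy)-2-methoxy-6-propylbenzoate | CCCc1cc(OCc2ccccc2)cc(OC)c1C(=O)OC | intermediate
4 | methyl 4-hydroxy-2-methoxy-6-propylbenzoate | CCCc1cc(O)cc(OC)c1C(=O)OC | intermediate
5 | hex-2-ynoic acid | CCCC#CC(=O)O | starting material
6 | 4-(methoxycarbonyl)-3-methoxy-5-propylphenyl hex-2-ynoate | CCCC#CC(=O)Oc1cc(CCC)c(C(=O)OC)c(OC)c1 | intermediate
7 | methyl acetoacetate | CC(=O)CC(=O)OC | starting material
8 | methyl 3-(trimethylsilyloxy)but-2-enoate (E/Z mixture) | CC(=CC(=O)OC)O[Si](C)(C)C | intermediate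
9 | lithium 1-methoxy-3-(trimethylsilyloxy)buta-1,3-dien-1-olate | C=C(O[Si](C)(C)C)C=C(OC)[O-].[Li+] | intermediate (not isolated)
10 | 1-methoxy-1,3-bis(trimethylsilyloxy)buta-1,3-diene | C=C(O[Si](C)(C)C)C=C(OC)O[Si](C)(C)C | intermediate
11 | 4-(methoxycarbonyl)-3-methoxy-5-propylphenyl 6-methoxy-2-propyl-4,6-bis(trimethylsilyloxy)cyclohexa-1,4-diene-1-carboxylate (racemic) | CCCC1=C(C(=O)Oc2cc(CCC)c(C(=O)OC)c(OC)c2)C(OC)(O[Si](C)(C)C)C=C(O[Si](C)(C)C)C1 | intermediate (not isolated)
12 | 4-(methoxycarbonyl)-3-methoxy-5-propylphenyl 6-propyl-2,4-bis(trimethylsilyloxy)benzoate | CCCc1cc(O[Si](C)(C)C)cc(O[Si](C)(C)C)c1C(=O)Oc1cc(CCC)c(C(=O)OC)c(OC)c1 | intermediate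
13 | 4-(methoxycarbonyl)-3-methoxy-5-propylphenyl 2,4-dihydroxy-6-propylbenzoate | CCCc1cc(O)cc(O)c1C(=O)Oc1cc(CCC)c(C(=O)OC)c(OC)c1 | target

**Step count**

Total: 8 steps. Longest linear sequence: 6 steps (1, 2, 3, 4, 7, 8); the diene branch (steps 5 and 6) joins at step 7.

**Steps most likely to fail**

Step 7. The internal ynoate may add too slowly, so that the diene decays thermally first, or the hexynoyl group may be transferred from the phenol ester to the diene. The fallback gives up ring construction for a classical depside coupling; it sets out from 1 and 4 and comes back at 13. Compound 1 would be benzylated twice (BnBr in excess, K2CO3, DMF, 60 °C) to methyl 2,4-bis(benzyloxy)-6-propylbenzoate F1. The hindered ester would be saponified (KOH, aqueous DMSO, 90 °C) to 2,4-bis(benzyloxy)-6-propylbenzoic acid F2. This acid would be joined to phenol 4 through its mixed trifluoroacetic anhydride (TFAA, toluene, rt) to give 4-(methoxycarbonyl)-3-methoxy-5-propylphenyl 2,4-bis(benzyloxy)-6-propylbenzoate F3. Hydrogenolysis (H2, Pd/C, EtOAc) would then deliver 13.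

Step 4. DMAP may add in conjugate fashion to the activated ynoate, and the O-acylisourea may rearrange to an N-acylurea before the phenol is acylated. The fallback removes both the carbodiimide and the nucleophilic catalyst by preforming the acyl donor; it sets out from 5 and comes back at 6. Acid 5 would be converted with oxalyl chloride and catalytic DMF in CH2Cl2 into hex-2-ynoyl chloride F4. This would be added to phenol 4 and i-Pr2NEt in CH2Cl2 at −20 °C to give 6.

Step 6. γ-Deprotonation may be incomplete, some silylation may occur on carbon, and the ketene silyl acetal may hydrolyse during isolation, so that the diene reaches the key step impure. The fallback builds the same two ring A bonds with a sturdier cyclic diene and aromatises by cycloreversion (Alder–Rickert sequence). It sets out from 6, with purchased dimedone as the new input, and comes back at 12. Dimedone would be O-silylated (TMSCl, Et3N) to 5,5-dimethyl-3-(trimethylsilyloxy)cyclohex-2-en-1-one F5. Enolisation toward the methylene next to the carbonyl and silylation (LiN(iPr)2, then TMSCl, THF, −78 °C) would give 5,5-dimethyl-1,3-bis(trimethylsilyloxy)cyclohexa-1,3-diene F6. Heating F6 with 6 (neat, 140–160 °C) should give 4-(methoxycarbonyl)-3-methoxy-5-propylphenyl 8,8-dimethyl-3-propyl-1,5-bis(trimethylsilyloxy)bicyclo[2.2.2]octa-2,5-diene-2-carboxylate F7. This adduct should lose isobutene by retro-Diels–Alder reaction at the same temperature and give 12.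

**Further compounds**

F1 | step 7 | methyl 2,4-bis(benzyloxy)-6-propylbenzoate | CCCc1cc(OCc2ccccc2)cc(OCc2ccccc2)c1C(=O)OC
F2 | step 7 | 2,4-bis(benzyloxy)-6-propylbenzoic acid | CCCc1cc(OCc2ccccc2)cc(OCc2ccccc2)c1C(=O)O
F3 | step 7 | 4-(methoxycarbonyl)-3-methoxy-5-propylphenyl 2,4-bis(benzyloxy)-6-propylbenzoate | CCCc1cc(OCc2ccccc2)cc(OCc2ccccc2)c1C(=O)Oc1cc(CCC)c(C(=O)OC)c(OC)c1
F4 | step 4 | hex-2-ynoyl chloride | CCCC#CC(Cl)=O
F5 | step 6 | 5,5-dimethyl-3-(trimethylsilyloxy)cyclohex-2-en-1-one | CC1(C)CC(=O)C=C(O[Si](C)(C)C)C1
F6 | step 6 | 5,5-dimethyl-1,3-bis(trimethylsilyloxy)cyclohexa-1,3-diene | CC1(C)CC(O[Si](C)(C)C)=CC(O[Si](C)(C)C)=C1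
F7 | step 6 | 4-(methoxycarbonyl)-3-methoxy-5-propylphenyl 8,8-dimethyl-3-propyl-1,5-bis(trimethylsilyloxy)bicyclo[2.2.2]octa-2,5-diene-2-carboxylate (racemic) | CCCC1=C(C(=O)Oc2cc(CCC)c(C(=O)OC)c(OC)c2)C2(O[Si](C)(C)C)C=C(O[Si](C)(C)C)C1C(C)(C)C2
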